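## Retrosynthetic overview

1. The two angelates go on last, one at a time, both from one batch of the mixed anhydride 20 of angelic acid: target 23 ⇐ 8,9-diol 22 ⇐ 8,9-cyclic carbonate 18. The C7 and C8 oxygens are relayed from the C9 hydroxyl of 15 (Boc carbonate, anti epoxidation, carbonate opening at C8 with inversion).
2. Key disconnection: bicyclo[3.1.1]heptenone 15 ⇐ 1-siloxy-2-endo-aminonorbornene 13 by deaminative ring contraction. C10 shifts from C1 to C11, the five-membered ring becomes the cyclobutane and C1 becomes the enone carbonyl.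
3. 13 ⇐ intramolecular Diels–Alder reaction of a 1-siloxycyclopentadiene with a tethered (E)-nitroalkene, which builds the norbornene and the seven-membered ring in one step.
4. Diels–Alder precursor ⇐ aldol union of methyl ketone (S)-7 (from 3-methylcyclopent-2-en-1-one by C-acetylation and asymmetric methylation) with nitro-enal 4 (from 2,2-dimethylbut-3-en-1-ol).
5. Ring order: cyclopentenone (purchased) → norbornene plus cycloheptane → cyclobutane plus cyclohexenone (ring contraction).

Assumption: carbons keep the longipinane numbers of the target in every intermediate (C1 ring carbonyl, C2=C3(Me), C4, C5, C6(Me)2, C7, C8, C9, C10(Me), C11); "C11 side" and "C4 side" name the two faces of the seven-membered ring; 2,2-dimethylbut-3-en-1-ol is taken as purchasable.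

## Route

Step 1
Reactants: 1 2,2-dimethylbut-3-en-1-ol
Product: 3 (E)-2,2-dimethyl-4-nitrobut-3-en-1-ol, via iodonitro adduct 2 (not isolated)
Conditions: AgNO2, I2, Et2O, 0 → 23 °C; then Et3N, 0 °C
Reagents that add atoms: silver nitrite, [Ag+].[O-]N=O
Why: Nitryl iodide made in the flask adds across the terminal alkene with nitro at the terminal carbon, and E1cB loss of HI with Et3N gives the conjugated (E)-nitroalkene (iodonitration–dehydroiodination).

Step 2
Reactants: 3 (E)-2,2-dimethyl-4-nitrobut-3-en-1-ol
Product: 4 (E)-2,2-dimethyl-4-nitrobut-3-enal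
Conditions: Dess–Martin periodinane, CH2Cl2, 23 °C
Reagents that add atoms: none
Why: Dess–Martin oxidation converts the neopentyl primary alcohol into the non-enolisable aldehyde under neutral conditions that leave the nitroalkene untouched.

Step 3
Reactants: 5 3-methylcyclopent-2-en-1-one
Product: 6 5-acetyl-3-methylcyclopent-2-en-1-one
Conditions: LiN(iPr)2 (2.2 equiv), THF, −78 °C; 1-acetylimidazole; aq. NH4Cl
Reagents that add atoms: 1-acetylimidazole, CC(=O)n1ccnc1
Why: Kinetic α′-deprotonation of the enone followed by Claisen-type C-acylation with an acyl imidazole gives the β-diketone, the second equivalent of base taking up its acidic proton.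

Step 4
Reactants: 6 5-acetyl-3-methylcyclopent-2-en-1-one
Product: 7 (S)-5-acetyl-3,5-dimethylcyclopent-2-en-1-one
Conditions: MeI, Cs2CO3, toluene, −20 °C, 3,4,5-trifluorophenyl-substituted N-spiro bis(binaphthyl)ammonium bromide (2 mol%, the enantiomer that gives (S)-7)
Reagents that add atoms: iodomethane, CI
Why: Asymmetric phase-transfer C-alkylation in which the chiral ammonium cation shields one face of the β-diketone enolate, so that methylation creates the C10 quaternary stereocenter from which every other stereocenter is relayed.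

Step 5
Reactants: 7 (S)-5-acetyl-3,5-dimethylcyclopent-2-en-1-one; 4 (E)-2,2-dimethyl-4-nitrobut-3-enal
Product: 9 (E)-1-[(1S)-1,4-dimethyl-2-oxocyclopent-3-en-1-yl]-4,4-dimethyl-6-nitro-1-oxohex-5-en-3-yl acetate (C7 epimers), via lithium aldolate 8 (not isolated)
Conditions: LiN(iPr)2 (1.05 equiv), THF, −78 °C; 4, 5 min; Ac2O, −78 → 0 °C
Reagents that add atoms: acetic anhydride, CC(=O)OC(C)=O
Why: Directed aldol addition of the kinetic acetyl enolate to the non-enolisable aldehyde (faster at −78 °C than Michael addition to the β-tert-alkyl nitroalkene) with in-flask acetylation to block retro-aldol; the C7 configuration is irrelevant because C7 becomes sp2 in step 7.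

Step 6
Reactants: 9 aldol acetate
Product: 11 Diels–Alder adduct (norbornene with C1–OTBS, C11–NO2 endo, C6 exo on C5, C10–Me syn to C2=C3, seven-membered ring C4–C5–C6–C7(OAc)–C8–C9(=O)–C10; C7 epimers), via siloxydiene 10 (not isolated)
Conditions: TBSOTf (1.15 equiv), Et3N, CH2Cl2, −78 → 0 °C; NaHCO3 wash; toluene, 23 → 45 °C
Reagents that add atoms: tert-butyldimethylsilyl trifluoromethanesulfonate, CC(C)(C)[Si](C)(C)OS(=O)(=O)C(F)(F)F
Why: Soft γ-enolisation of the enone gives the 1-siloxycyclopentadiene, which undergoes an intramolecular Diels–Alder reaction in which the tether from C10 forces addition on its own face (C6 exo), the (E)-alkene places NO2 endo, and the donor-polarised diene bonds C4 to the electrophilic C5, so C1, C4, C5 and C11 are set relative to C10.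

Step 7
Reactants: 11 Diels–Alder adduct
Product: 12 dienone (as 11 but with the C9(=O)–C8H=C7H enone)
Conditions: DBU (1.2 equiv), CH2Cl2, 0 → 23 °C
Reagents that add atoms: none
Why: E1cB elimination of acetate from the β-acetoxy ketone gives the ring (Z)-enone, while the reversibly deprotonated C11 nitro centre returns to the endo position trans to the exo C6 substituent.

Step 8
Reactants: 12 dienone
Product: 13 amino alcohol (C11–NH2 endo, (9R)-C9–OH on the C11 side, C1–OTBS, C7=C8)
Conditions: LiAlH4, THF, −78 → 50 °C; H2O, aq. NaOH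
Reagents that add atoms: none
Why: Hydride adds 1,2 to the enone from the open face of the seven-membered ring (the other face is blocked by the C1–C11 bridge), which sets C9, and the secondary nitro group is reduced to the primary amine with retention at C11.

Step 9
Reactants: 13 amino alcohol
Product: 15 (4R,5S,9R,10R,11R)-9-hydroxylongipina-2,7-dien-1-one, via diazonium acetate 14 (not isolated)
Conditions: NaNO2, AcOH/H2O/THF, 0 °C
Reagents that add atoms: none
Why: Proposed new method: a Tiffeneau–Demjanov-type deaminative semipinacol ring contraction of a bridgehead-oxygenated 2-endo-aminonorbornene, in which the endo C11–N2+ bond is antiperiplanar only to C1–C10, so C10 migrates to C11 (inversion at C11, retention at C10) while the siloxy oxygen turns C1 into the conjugated ketone, contracting the five-membered ring to the cyclobutane of the bicyclo[3.1.1]heptenone; the closest known reaction type is the nitrous acid deamination of cyclic 1,2-amino alcohols with ring contraction, not yet shown for a norbornene-to-pinane-type change of skeleton.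

Step 10
Reactants: 15 tricyclic allylic alcohol
Product: 16 (9R)-9-tert-butoxycarbonyloxy derivative of 15
Conditions: Boc2O, DMAP (0.2 equiv), MeCN, 23 °C
Reagents that add atoms: di-tert-butyl dicarbonate, CC(C)(C)OC(=O)OC(=O)OC(C)(C)C
Why: DMAP-catalysed carbonate formation at the only hydroxyl installs the group that will later deliver oxygen to C8.

Step 11
Reactants: 16 Boc carbonate
Product: 17 7,8-epoxide of 16 (epoxide oxygen on the C4 side, trans to O9)
Conditions: m-CPBA, CH2Cl2, 0 °C
Reagents that add atoms: 3-chloroperoxybenzoic acid, OOC(=O)c1cccc(Cl)c1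
Why: Prilezhaev epoxidation of the only electron-rich alkene (the enone alkene is inert) takes place anti to the bulky allylic carbonate, which sets C7.

Step 12
Reactants: 17 epoxy carbonate
Product: 18 8,9-cyclic carbonate with free C7–OH (O8 and O9 on the C11 side, O7 on the C4 side)
Conditions: BF3·OEt2 (0.2 equiv), CH2Cl2, −40 °C
Reagents that add atoms: none
Why: The Lewis acid-activated epoxide is opened by the carbonate carbonyl oxygen in a 5-exo attack at C8 with inversion and loss of isobutene, giving the cis-8,9-carbonate and the C7 hydroxyl trans to O8.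

Step 13
Reactants: 19 angelic acid
Product: 20 (Z)-2-methylbut-2-enoic 2,4,6-trichlorobenzoic anhydride
Conditions: 2,4,6-Cl3C6H2COCl (1.0 equiv), Et3N (1.0 equiv), toluene, 23 °C; filter, concentrate; kept as a toluene stock solution
Reagents that add atoms: 2,4,6-trichlorobenzoyl chloride, O=C(Cl)c1c(Cl)cc(Cl)cc1Cl
Why: Acyl substitution of the acid chloride by the triethylammonium carboxylate gives the Yamaguchi-type mixed anhydride without a nucleophilic catalyst, so the Z geometry is kept; one batch serves both esterifications.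

Step 14
Reactants: 18 carbonate alcohol; 20 mixed anhydride
Product: 21 7-O-angeloyl 8,9-cyclic carbonate
Conditions: 20 (3 equiv), toluene, 80 °C
Reagents that add atoms: none
Why: Yamaguchi-type esterification in which the single free hydroxyl attacks the angeloyl carbonyl of the mixed anhydride (the trichlorobenzoyl carbonyl is shielded by its two ortho chlorines), with no nucleophilic catalyst that could cause Z-to-E isomerisation of the angelate.

Step 15
Reactants: 21 angeloyl carbonate
Product: 22 7-O-angeloyl 8,9-diol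
Conditions: K2CO3 (0.1 equiv), MeOH, 0 °C
Reagents that add atoms: none
Why: Base-catalysed methanolysis cleaves the five-membered cyclic carbonate much faster than the hindered α,β-unsaturated ester and frees the cis-8,9-diol.

Step 16
Reactants: 22 7-O-angeloyl 8,9-diol; 20 mixed anhydride
Product: 23 target
Conditions: 20 (1.1 equiv), toluene, 23 → 50 °C
Reagents that add atoms: none
Why: A second Yamaguchi-type esterification with about one equivalent of the mixed anhydride acylates C8–OH, the less hindered of the two hydroxyls (C9–OH is neopentylic to the quaternary C10), which completes the target.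

## Compound list

1 | 2,2-dimethylbut-3-en-1-ol | C=CC(C)(C)CO | starting material
2 | 3-iodo-2,2-dimethyl-4-nitrobutan-1-ol (racemic) | OCC(C)(C)C(I)C[N+](=O)[O-] | intermediate
3 | (E)-2,2-dimethyl-4-nitrobut-3-en-1-ol | OCC(C)(C)/C=C/[N+](=O)[O-] | intermediate
4 | (E)-2,2-dimethyl-4-nitrobut-3-enal | O=CC(C)(C)/C=C/[N+](=O)[O-] | intermediate
5 | 3-methylcyclopent-2-en-1-one | CC1=CC(=O)CC1 | starting material
6 | 5-acetyl-3-methylcyclopent-2-en-1-one (β-diketone, largely enolised) | CC(=O)C1CC(C)=CC1=O | intermediate
7 | (S)-5-acetyl-3,5-dimethylcyclopent-2-en-1-one | CC(=O)[C@]1(C)CC(C)=CC1=O | intermediate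
8 | lithium (E)-1-[(1S)-1,4-dimethyl-2-oxocyclopent-3-en-1-yl]-4,4-dimethyl-6-nitro-1-oxohex-5-en-3-olate (C7 epimers) | [Li+].[O-]C(CC(=O)[C@]1(C)CC(C)=CC1=O)C(C)(C)/C=C/[N+](=O)[O-] | intermediate
9 | (E)-1-[(1S)-1,4-dimethyl-2-oxocyclopent-3-en-1-yl]-4,4-dimethyl-6-nitro-1-oxohex-5-en-3-yl acetate (C7 epimers) | CC(=O)OC(CC(=O)[C@]1(C)CC(C)=CC1=O)C(C)(C)/C=C/[N+](=O)[O-] | intermediate
10 | 1-tert-butyldimethylsilyloxy-cyclopenta-1,3-diene derived from 9 (C10 configuration unchanged, C7 epimers) | CC(=O)OC(CC(=O)[C@]1(C)C=C(C)C=C1O[Si](C)(C)C(C)(C)C)C(C)(C)/C=C/[N+](=O)[O-] | intermediate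
11 | Diels–Alder adduct: norbornene with C1–OTBS, C3–Me, C11–NO2 endo, C5–C6 exo, C10–Me syn to C2=C3, ring C4–C5–C6(Me)2–C7(OAc)–C8H2–C9(=O)–C10 (C7 epimers) | O=C1CC(OC(C)=O)C(C)(C)[C@@H]2[C@@H]([N+](=O)[O-])[C@@]3(O[Si](C)(C)C(C)(C)C)C=C(C)[C@@H]2[C@@]13C | intermediate
12 | dienone: as 11 with C9(=O)–C8H=C7H | O=C1C=CC(C)(C)[C@@H]2[C@@H]([N+](=O)[O-])[C@@]3(O[Si](C)(C)C(C)(C)C)C=C(C)[C@@H]2[C@@]13C | intermediate
13 | amino alcohol: as 12 with C11–NH2 (endo) and (9R)-C9–OH on the C11 side | O[C@@H]1C=CC(C)(C)[C@@H]2[C@@H](N)[C@@]3(O[Si](C)(C)C(C)(C)C)C=C(C)[C@@H]2[C@@]13C | intermediate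
14 | C11 diazonium acetate of 13 | CC(=O)[O-].O[C@@H]1C=CC(C)(C)[C@@H]2[C@@H]([N+]#N)[C@@]3(O[Si](C)(C)C(C)(C)C)C=C(C)[C@@H]2[C@@]13C | intermediate
15 | (4R,5S,9R,10R,11R)-9-hydroxylongipina-2,7-dien-1-one (OH on the C11 side) | O[C@@H]1C=CC(C)(C)[C@@H]2[C@H]3C(=O)C=C(C)[C@@H]2[C@]31C | intermediate
16 | (9R)-9-tert-butoxycarbonyloxy derivative of 15 | CC(C)(C)OC(=O)O[C@@H]1C=CC(C)(C)[C@@H]2[C@H]3C(=O)C=C(C)[C@@H]2[C@]31C | intermediate
17 | 7,8-epoxide of 16, epoxide oxygen on the C4 side | CC(C)(C)OC(=O)O[C@@H]1[C@H]2O[C@H]2C(C)(C)[C@@H]3[C@H]4C(=O)C=C(C)[C@@H]3[C@]41C | intermediate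
18 | 7-hydroxylongipin-2-en-1-one 8,9-cyclic carbonate (O8, O9 on the C11 side; O7 on the C4 side) | O[C@@H]1[C@H]2OC(=O)O[C@H]2[C@@]3(C)[C@@H]4C(=O)C=C(C)[C@H]3[C@@H]4C1(C)C | intermediate
19 | angelic acid, (Z)-2-methylbut-2-enoic acid | C/C=C(/C)C(=O)O | starting material
20 | (Z)-2-methylbut-2-enoic 2,4,6-trichlorobenzoic anhydride | C/C=C(/C)C(=O)OC(=O)c1c(Cl)cc(Cl)cc1Cl | intermediate
21 | 7-O-angeloyl derivative of 18 | C/C=C(/C)C(=O)O[C@@H]1[C@H]2OC(=O)O[C@H]2[C@@]3(C)[C@@H]4C(=O)C=C(C)[C@H]3[C@@H]4C1(C)C | intermediate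
22 | 7-O-angeloyl-8,9-dihydroxylongipin-2-en-1-one | C/C=C(/C)C(=O)O[C@@H]1[C@@H](O)[C@@H](O)[C@@]2(C)[C@@H]3C(=O)C=C(C)[C@H]2[C@@H]3C1(C)C | intermediate
23 | (4R,5S,7S,8S,9S,10R,11R)-7,8-bis(angeloyloxy)-9-hydroxylongipin-2-en-1-one | C/C=C(/C)C(=O)O[C@@H]1[C@@H](OC(=O)/C(C)=C\C)C(C)(C)[C@@H]2[C@H]3C(=O)C=C(C)[C@@H]2[C@@]3(C)[C@@H]1O | target

## Step count and risks

Total steps: 16. Longest linear sequence: 13 (steps 3 to 12 and 14 to 16, from 3-methylcyclopent-2-en-1-one); steps 1 and 2 (to 4) and step 13 (to 20) are side branches.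

**Step 9 (the proposed new step).** The diazonium ion may be captured by solvent or by the C2=C3 π bond instead of triggering the C10 shift. The fallback uses known chemistry, sets out from 13 and comes back at 15. Exhaustive N-methylation (MeI, K2CO3, MeCN) gives the trimethylammonium iodide F1. Bu4NF in THF at 40 °C then removes the bridgehead silyl group, and the alkoxide expels trimethylamine as the antiperiplanar C10 migrates. This is the classical base-induced semipinacol rearrangement of β-hydroxy quaternary ammonium salts; it runs in an anionic, concerted manifold with no free carbocation.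

**Step 6.** The C9 ketone may be silylated in competition, the diene may isomerise, or the cycloaddition that forms the seven-membered ring may be slow. The fallback sets out from 7 (with 4) and comes back at 12; it reverses the order of the two unions. TBSOTf and Et3N convert 7 into the siloxydiene F2. An intermolecular Diels–Alder reaction with 4 (toluene, 23 °C) gives the keto aldehyde adduct F3. An intramolecular aldol condensation (pyrrolidine, AcOH, CH2Cl2) between the acetyl methyl and the aldehyde then closes the seven-membered ring and dehydrates to 12. Any adduct formed on the methyl face cannot close and is removed.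

**Step 4.** The methylation may give insufficient enantioselectivity, and all later stereocontrol depends on C10. The fallback sets out from 6 and comes back at 7. Palladium-catalysed asymmetric allylic alkylation ([Pd(C3H5)Cl]2, DACH-phenyl Trost ligand, allyl acetate, Cs2CO3) gives the allyl diketone F4. Ozonolysis of the terminal alkene (O3, CH2Cl2, −78 °C; Me2S) gives the aldehyde F5. Decarbonylation with stoichiometric RhCl(PPh3)3 (toluene, 110 °C) turns the CH2CHO group into the methyl group of 7.

## Further compounds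

F1 | step 9 | N,N,N-trimethylammonium iodide of 13 (C11 endo) | O[C@@H]1C=CC(C)(C)[C@@H]2[C@@H]([N+](C)(C)C)[C@@]3(O[Si](C)(C)C(C)(C)C)C=C(C)[C@@H]2[C@@]13C.[I-]
F2 | step 6 | 5-acetyl-1-tert-butyldimethylsilyloxy-3,5-dimethylcyclopenta-1,3-diene (C10 configuration as in 7) | CC(=O)[C@]1(C)C=C(C)C=C1O[Si](C)(C)C(C)(C)C
F3 | step 6 | intermolecular adduct: norbornene with C1–OTBS, C11–NO2 endo, C5 exo-C(Me)2CHO, C10 bearing methyl (syn to C2=C3) and acetyl | O=CC(C)(C)[C@@H]1[C@@H]([N+](=O)[O-])[C@@]2(O[Si](C)(C)C(C)(C)C)C=C(C)[C@@H]1[C@@]2(C)C(C)=O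
F4 | step 4 | (S)-5-acetyl-5-allyl-3-methylcyclopent-2-en-1-one | CC(=O)[C@]1(CC=C)CC(C)=CC1=O
F5 | step 4 | (R)-2-(1-acetyl-3-methyl-5-oxocyclopent-3-en-1-yl)acetaldehyde | CC(=O)[C@]1(CC=O)CC(C)=CC1=O
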